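**Retrosynthetic overview**

- Acid last: the terminal (E)-methyl of the intact nerolidol chain is oxidised after the core is built, and the two silyl groups come off in the final step.
- Five-membered ring (formed second): the C2–O bond is closed by SN2 attack of the vinylogous-ester carbonyl oxygen on a C2 sulfonate, which inverts C2 and places the ring oxygen next to the C7 carbinol.
- Key C–C bond C3–C3a: an α-iodo-β-methoxy enone acts as the α-cation (enolonium) equivalent of the cyclohexane-1,3-dione, so its normally nucleophilic α-carbon is joined as an electrophile to the carbon α to the C2 oxygen. The nucleophile is the primary boronate from catalytic enantioselective 1,2-diboration of the vinyl group of (S)-nerolidol.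
- Six-membered ring (formed first): intramolecular Claisen condensation of (R)-5-acetylbutyrolactone, made from (R)-5-oxotetrahydrofuran-2-carboxylic acid.
- Stereocentres: C7 from the chiral pool, the tertiary carbinol from (S)-nerolidol, C2 by catalyst control (set as R, inverted to S on ring closure).

Assumption: (S)-(+)-(E)-nerolidol (natural cabreuva-oil grade, high ee) and (R)-5-oxotetrahydrofuran-2-carboxylic acid (from D-glutamic acid) are bought, and the (R,R) phosphonite in step 6 is taken to give the (2R) boronate by analogy with simple 1-alkenes (its enantiomer is used if the sense is opposite).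

**Route**

Step 1
Reactants: 1 (R)-5-oxotetrahydrofuran-2-carboxylic acid
Product: 3 (R)-5-acetyldihydrofuran-2(3H)-one, via lactone acid chloride 2 (not isolated)
Conditions: (COCl)2, DMF (cat.), CH2Cl2, 0 °C to rt; then MeMgBr, CuI (5 mol%), THF, −78 °C
Reagents that add atoms: methylmagnesium bromide, C[Mg]Br
Why: Copper-catalysed acylation of the Grignard reagent by the acid chloride at −78 °C is faster than attack on the lactone or the new ketone (standard ketone synthesis for this lactone acid), and with no base present the stereocentre is not enolised.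

Step 2
Reactants: 3 (R)-5-acetyldihydrofuran-2(3H)-one
Product: 5 (R)-4-(tert-butyldimethylsilyloxy)cyclohexane-1,3-dione, via dilithium alkoxide-enolate of (R)-4-hydroxycyclohexane-1,3-dione 4 (not isolated)
Conditions: add 3 to LiN(SiMe3)2 (2.2 equiv), THF, −78 to 0 °C; then TBSOTf (1.05 equiv), −78 °C; 1 M HCl work-up
Reagents that add atoms: tert-butyldimethylsilyl triflate, CC(C)(C)[Si](C)(C)OS(=O)(=O)C(F)(F)F
Why: Proposed new method: inverse addition to excess amide gives the kinetic methyl-side enolate, which attacks the lactone carbonyl through a 7-oxabicyclo[2.2.1]heptane-type tetrahedral intermediate and expels the ring oxygen (intramolecular Claisen condensation; closest known reaction is the base-induced cyclisation of 5-oxohexanoates to cyclohexane-1,3-diones), the product is trapped as its dione enolate while the more nucleophilic alkoxide is silylated in the same flask, and the stereocentre is carried over from 1.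

Step 3
Reactants: 5 (R)-4-(tert-butyldimethylsilyloxy)cyclohexane-1,3-dione
Product: 6 (R)-6-(tert-butyldimethylsilyloxy)-3-methoxycyclohex-2-en-1-one
Conditions: Me2SO4, K2CO3, acetone, rt; chromatography
Reagents that add atoms: dimethyl sulfate, COS(=O)(=O)OC
Why: O-Alkylation of the 1,3-dione enolate with a hard methylating agent (vinylogous ester formation) is expected to favour the oxygen remote from the bulky silyloxy-bearing carbon, which leaves the carbonyl next to C–OTBS; the minor regioisomer is removed.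

Step 4
Reactants: 6 (R)-6-(tert-butyldimethylsilyloxy)-3-methoxycyclohex-2-en-1-one
Product: 7 (R)-6-(tert-butyldimethylsilyloxy)-2-iodo-3-methoxycyclohex-2-en-1-one
Conditions: N-iodosuccinimide, CH2Cl2, 0 °C to rt, dark
Reagents that add atoms: N-iodosuccinimide, O=C1CCC(=O)N1I
Why: Electrophilic α-iodination of the electron-rich β-alkoxy enone (enol-ether-type substitution) gives the α-iodo vinylogous ester, the electrophilic α-cation equivalent of the dione.

Step 5
Reactants: 8 (S,E)-nerolidol
Product: 9 triethyl{[(3S,6E)-3,7,11-trimethyldodeca-1,6,10-trien-3-yl]oxy}silane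
Conditions: TESOTf, 2,6-lutidine, CH2Cl2, −78 to 0 °C
Reagents that add atoms: triethylsilyl triflate, CC[Si](CC)(CC)OS(=O)(=O)C(F)(F)F
Why: Silyl triflate protection of the hindered tertiary allylic alcohol (standard silylation) masks a hydroxyl that would bind boron in step 6 and could form an epoxide in step 7.

Step 6
Reactants: 9 triethyl{[(3S,6E)-3,7,11-trimethyldodeca-1,6,10-trien-3-yl]oxy}silane; 7 (R)-6-(tert-butyldimethylsilyloxy)-2-iodo-3-methoxycyclohex-2-en-1-one
Product: 12 (6R)-6-(tert-butyldimethylsilyloxy)-2-[(2R,3S,6E)-2-hydroxy-3,7,11-trimethyl-3-(triethylsilyloxy)dodeca-6,10-dien-1-yl]-3-methoxycyclohex-2-en-1-one, via 1,2-bis(boronate) 10 (not isolated), via coupled secondary boronate 11 (not isolated)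
Conditions: B2pin2, Pt(dba)3 (3 mol%), (R,R)-3,5-diethylphenyl-TADDOL phenylphosphonite (6 mol%), THF, 60 °C; then 7, Pd(OAc)2 (2 mol%), RuPhos (2 mol%), KOH, THF/H2O 10:1, 70 °C; then NaOH, H2O2, 0 °C
Reagents that add atoms: hydrogen peroxide, OO
Why: Morken-type diboration/cross-coupling cascade in which platinum-catalysed enantioselective 1,2-diboration touches only the monosubstituted alkene and sets C2 under catalyst control (the neighbouring quaternary carbinol gives little bias), the primary C–B bond then undergoes Suzuki–Miyaura coupling with the α-iodo enone carbon, and oxidation of the secondary C–B bond with retention gives the (2R) alcohol.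

Step 7
Reactants: 12 (6R)-6-(tert-butyldimethylsilyloxy)-2-[(2R,3S,6E)-2-hydroxy-3,7,11-trimethyl-3-(triethylsilyloxy)dodeca-6,10-dien-1-yl]-3-methoxycyclohex-2-en-1-one
Product: 15 (2S,7R)-7-(tert-butyldimethylsilyloxy)-2-[(2S,5E)-6,10-dimethyl-2-(triethylsilyloxy)undeca-5,9-dien-2-yl]-3,5,6,7-tetrahydro-1-benzofuran-4(2H)-one, via secondary mesylate 13 (not isolated), via methoxy-oxocarbenium mesylate 14 (not isolated)
Conditions: Ms2O, 2,6-lutidine, DMAP (cat.), CH2Cl2, 0 °C; then MeCN, 70 °C
Reagents that add atoms: none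
Why: Intramolecular SN2 O-alkylation (5-exo-tet) of the mesylate by the vinylogous-ester carbonyl oxygen, the only nucleophilic oxygen within reach, inverts C2 to S and fixes the ring oxygen on the carbon next to C–OTBS, and the methoxy-oxocarbenium ion is then demethylated by mesylate (alkylative cyclisation with dealkylation, as in halo-etherifications of 2-alkyl-3-alkoxyenones).

Step 8
Reactants: 15 (2S,7R)-7-(tert-butyldimethylsilyloxy)-2-[(2S,5E)-6,10-dimethyl-2-(triethylsilyloxy)undeca-5,9-dien-2-yl]-3,5,6,7-tetrahydro-1-benzofuran-4(2H)-one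
Product: 16 (2S,7R)-7-(tert-butyldimethylsilyloxy)-2-[(2S,5E,9E)-11-hydroxy-6,10-dimethyl-2-(triethylsilyloxy)undeca-5,9-dien-2-yl]-3,5,6,7-tetrahydro-1-benzofuran-4(2H)-one
Conditions: SeO2 (0.3 equiv), t-BuOOH, salicylic acid (cat.), CH2Cl2, rt
Reagents that add atoms: selenium dioxide, O=[Se]=O (oxygen carrier); tert-butyl hydroperoxide, CC(C)(C)OO (terminal oxidant)
Why: Sharpless–Umbreit allylic oxidation (ene reaction then [2,3]-shift) is selective for the (E)-methyl of the terminal isopropylidene group and gives the (E)-allylic alcohol, while the push-pull enol ether double bond is too electron-poor to react.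

Step 9
Reactants: 16 (2S,7R)-7-(tert-butyldimethylsilyloxy)-2-[(2S,5E,9E)-11-hydroxy-6,10-dimethyl-2-(triethylsilyloxy)undeca-5,9-dien-2-yl]-3,5,6,7-tetrahydro-1-benzofuran-4(2H)-one
Product: 18 (2E,6E,10S)-10-[(2S,7R)-7-(tert-butyldimethylsilyloxy)-4-oxo-2,3,4,5,6,7-hexahydro-1-benzofuran-2-yl]-2,6-dimethyl-10-(triethylsilyloxy)undeca-2,6-dienoic acid, via enal 17 (not isolated)
Conditions: TEMPO (cat.), PhI(OAc)2, CH2Cl2, rt; then NaClO2, NaH2PO4, 2-methyl-2-butene, t-BuOH/H2O, 0 °C to rt
Reagents that add atoms: sodium chlorite, [Na+].[O-]Cl=O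
Why: Oxoammonium (TEMPO) oxidation of the primary allylic alcohol to the enal followed by Pinnick oxidation in the same flask gives the acid without touching the E-alkene, the silyl ethers or the enol ether, because HOCl is trapped by 2-methyl-2-butene.

Step 10
Reactants: 18 (2E,6E,10S)-10-[(2S,7R)-7-(tert-butyldimethylsilyloxy)-4-oxo-2,3,4,5,6,7-hexahydro-1-benzofuran-2-yl]-2,6-dimethyl-10-(triethylsilyloxy)undeca-2,6-dienoic acid
Product: 19 (2E,6E,10S)-10-hydroxy-10-[(2S,7R)-7-hydroxy-4-oxo-2,3,4,5,6,7-hexahydro-1-benzofuran-2-yl]-2,6-dimethylundeca-2,6-dienoic acid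
Conditions: HF·pyridine, excess pyridine, THF, 0 °C to rt
Reagents that add atoms: none
Why: Buffered fluoride cleaves both silyl ethers (standard desilylation) under conditions mild enough to avoid ionisation of the allylic-type C7 hydroxyl, so the three stereocentres reach the target unchanged.

**Compound list**

1 | (R)-5-oxotetrahydrofuran-2-carboxylic acid | OC(=O)[C@H]1CCC(=O)O1 | starting material
2 | (R)-5-oxotetrahydrofuran-2-carbonyl chloride | ClC(=O)[C@H]1CCC(=O)O1 | intermediate
3 | (R)-5-acetyldihydrofuran-2(3H)-one | CC(=O)[C@H]1CCC(=O)O1 | intermediate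
4 | dilithium alkoxide-enolate of (R)-4-hydroxycyclohexane-1,3-dione | [Li+].[Li+].[O-][C@@H]1CCC(=O)C=C1[O-] | intermediate
5 | (R)-4-(tert-butyldimethylsilyloxy)cyclohexane-1,3-dione | O=C1CC(=O)[C@H](O[Si](C)(C)C(C)(C)C)CC1 | intermediate
6 | (R)-6-(tert-butyldimethylsilyloxy)-3-methoxycyclohex-2-en-1-one | COC1=CC(=O)[C@H](O[Si](C)(C)C(C)(C)C)CC1 | intermediate
7 | (R)-6-(tert-butyldimethylsilyloxy)-2-iodo-3-methoxycyclohex-2-en-1-one | COC1=C(I)C(=O)[C@H](O[Si](C)(C)C(C)(C)C)CC1 | intermediate
8 | (S,E)-nerolidol, (3S,6E)-3,7,11-trimethyldodeca-1,6,10-trien-3-ol | C/C(=C\CC[C@](C)(O)C=C)CCC=C(C)C | starting material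
9 | triethyl{[(3S,6E)-3,7,11-trimethyldodeca-1,6,10-trien-3-yl]oxy}silane | C/C(=C\CC[C@](C)(O[Si](CC)(CC)CC)C=C)CCC=C(C)C | intermediate
10 | triethyl{[(2R,3S,6E)-3,7,11-trimethyl-1,2-bis(4,4,5,5-tetramethyl-1,3,2-dioxaborolan-2-yl)dodeca-6,10-dien-3-yl]oxy}silane | C/C(=C\CC[C@](C)(O[Si](CC)(CC)CC)[C@H](B1OC(C)(C)C(C)(C)O1)CB2OC(C)(C)C(C)(C)O2)CCC=C(C)C | intermediate
11 | (6R)-6-(tert-butyldimethylsilyloxy)-3-methoxy-2-[(2R,3S,6E)-3,7,11-trimethyl-2-(4,4,5,5-tetramethyl-1,3,2-dioxaborolan-2-yl)-3-(triethylsilyloxy)dodeca-6,10-dien-1-yl]cyclohex-2-en-1-one | C/C(=C\CC[C@](C)(O[Si](CC)(CC)CC)[C@H](B1OC(C)(C)C(C)(C)O1)CC2=C(OC)CC[C@@H](O[Si](C)(C)C(C)(C)C)C2=O)CCC=C(C)C | intermediate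
12 | (6R)-6-(tert-butyldimethylsilyloxy)-2-[(2R,3S,6E)-2-hydroxy-3,7,11-trimethyl-3-(triethylsilyloxy)dodeca-6,10-dien-1-yl]-3-methoxycyclohex-2-en-1-one | C/C(=C\CC[C@](C)(O[Si](CC)(CC)CC)[C@H](O)CC1=C(OC)CC[C@@H](O[Si](C)(C)C(C)(C)C)C1=O)CCC=C(C)C | intermediate
13 | (2R)-methanesulfonate of 12 | C/C(=C\CC[C@](C)(O[Si](CC)(CC)CC)[C@H](OS(C)(=O)=O)CC1=C(OC)CC[C@@H](O[Si](C)(C)C(C)(C)C)C1=O)CCC=C(C)C | intermediate
14 | (2S,7R)-4-methoxy-2,3,6,7-tetrahydro-5H-1-benzofuran-1-ium methanesulfonate carrying the 7-OTBS group and the silylated side chain | C/C(=C\CC[C@](C)(O[Si](CC)(CC)CC)[C@@H]1CC2=C(OC)CC[C@@H](O[Si](C)(C)C(C)(C)C)C2=[O+]1)CCC=C(C)C.CS(=O)(=O)[O-] | intermediate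
15 | (2S,7R)-7-(tert-butyldimethylsilyloxy)-2-[(2S,5E)-6,10-dimethyl-2-(triethylsilyloxy)undeca-5,9-dien-2-yl]-3,5,6,7-tetrahydro-1-benzofuran-4(2H)-one | C/C(=C\CC[C@](C)(O[Si](CC)(CC)CC)[C@@H]1CC2=C(O1)[C@H](O[Si](C)(C)C(C)(C)C)CCC2=O)CCC=C(C)C | intermediate
16 | (2S,7R)-7-(tert-butyldimethylsilyloxy)-2-[(2S,5E,9E)-11-hydroxy-6,10-dimethyl-2-(triethylsilyloxy)undeca-5,9-dien-2-yl]-3,5,6,7-tetrahydro-1-benzofuran-4(2H)-one | C/C(=C\CC[C@](C)(O[Si](CC)(CC)CC)[C@@H]1CC2=C(O1)[C@H](O[Si](C)(C)C(C)(C)C)CCC2=O)CC/C=C(\C)CO | intermediate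
17 | (2E,6E,10S)-10-[(2S,7R)-7-(tert-butyldimethylsilyloxy)-4-oxo-2,3,4,5,6,7-hexahydro-1-benzofuran-2-yl]-2,6-dimethyl-10-(triethylsilyloxy)undeca-2,6-dienal | C/C(=C\CC[C@](C)(O[Si](CC)(CC)CC)[C@@H]1CC2=C(O1)[C@H](O[Si](C)(C)C(C)(C)C)CCC2=O)CC/C=C(\C)C=O | intermediate
18 | (2E,6E,10S)-10-[(2S,7R)-7-(tert-butyldimethylsilyloxy)-4-oxo-2,3,4,5,6,7-hexahydro-1-benzofuran-2-yl]-2,6-dimethyl-10-(triethylsilyloxy)undeca-2,6-dienoic acid | C/C(=C\CC[C@](C)(O[Si](CC)(CC)CC)[C@@H]1CC2=C(O1)[C@H](O[Si](C)(C)C(C)(C)C)CCC2=O)CC/C=C(\C)C(=O)O | intermediate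
19 | (2E,6E,10S)-10-hydroxy-10-[(2S,7R)-7-hydroxy-4-oxo-2,3,4,5,6,7-hexahydro-1-benzofuran-2-yl]-2,6-dimethylundeca-2,6-dienoic acid (CNP0297149.1) | C/C(=C\CC[C@](C)(O)[C@@H]1CC2=C(O1)[C@H](O)CCC2=O)CC/C=C(\C)C(=O)O | target

**Count and risk**

Total steps: 10. Longest linear sequence: 9 (steps 1, 2, 3, 4, 6, 7, 8, 9, 10 from compound 1).

Three steps most likely to fail:

Step 6 (diboration/cross-coupling cascade). Hot aqueous KOH may epimerise C7, hydrolyse the vinylogous ester of 7 or trigger loss of the β-silyloxy boronate, and the sense of induction is assumed. The fallback sets out from 9 (with 7) and comes back at 12. Only the diboration of 9 to 10 is run, and 10 is oxidised (NaBO3, THF/H2O) to (2R,3S,6E)-3,7,11-trimethyl-3-(triethylsilyloxy)dodeca-6,10-diene-1,2-diol F1. The primary hydroxyl is tosylated (TsCl, Bu2SnO cat., Et3N) to give (2R,3S,6E)-2-hydroxy-3,7,11-trimethyl-3-(triethylsilyloxy)dodeca-6,10-dien-1-yl 4-methylbenzenesulfonate F2, and K2CO3 in MeOH closes it to (R)-2-[(2S,5E)-6,10-dimethyl-2-(triethylsilyloxy)undeca-5,9-dien-2-yl]oxirane F3 without touching C2. F3 and 7 are then joined by a nickel-catalysed reductive cross-electrophile coupling (NiCl2(dme), 4,4'-di-tert-butyl-2,2'-bipyridine, NaI, Zn, DMPU); iodide opens the epoxide at its terminal carbon and the resulting alkyl iodide couples with the vinyl iodide, giving 12 without strong base.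

Step 7 (SN2 ring closure at a secondary carbon next to a quaternary centre). Elimination or slow displacement may win. The fallback sets out from 9 (with 7) and comes back at 15. Step 6 is run with the enantiomeric phosphonite to give the C2 epimer (6R)-6-(tert-butyldimethylsilyloxy)-2-[(2S,3S,6E)-2-hydroxy-3,7,11-trimethyl-3-(triethylsilyloxy)dodeca-6,10-dien-1-yl]-3-methoxycyclohex-2-en-1-one F4. The hydroxyl is then used as the nucleophile instead of being turned into a leaving group: with PPTS in MeCN containing a little water at 40 °C it adds to the ring carbonyl (5-exo-trig hemiketal), water is lost to the same type of oxocarbenium ion as 14, and hydrolysis of the methyl enol ether gives 15 with retention at C2 (Stork–Danheiser-type carbonyl transposition). The regiochemistry of this acid-mediated closure is less secure than in the main route and would have to be checked.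

Step 2 (lactone Claisen condensation, with step 3 regiochemistry depending on it). Enolate equilibration could racemise C7 or the ring closure could fail. The fallback sets out from commercial 3-methoxycyclohex-2-en-1-one F5 and comes back at 6. Kinetic enolisation (LiN(iPr)2, TMSCl, THF, −78 °C) gives 2-(trimethylsilyloxy)-4-methoxycyclohexa-1,3-diene F6. An asymmetric Rubottom oxidation (Shi fructose-derived ketone, KHSO5, K2CO3 buffer, then mild acid) epoxidises the more electron-rich silyl enol ether double bond and gives (R)-6-hydroxy-3-methoxycyclohex-2-en-1-one F7. The configuration and ee are checked by Mosher ester, and the enantiomeric ketone catalyst is used if the sense is opposite. Silylation (TBSCl, imidazole, DMF) then gives 6, which also removes the regiochemical question of step 3.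

**Further compounds**

F1 | step 6 | (2R,3S,6E)-3,7,11-trimethyl-3-(triethylsilyloxy)dodeca-6,10-diene-1,2-diol | C/C(=C\CC[C@](C)(O[Si](CC)(CC)CC)[C@H](O)CO)CCC=C(C)C
F2 | step 6 | (2R,3S,6E)-2-hydroxy-3,7,11-trimethyl-3-(triethylsilyloxy)dodeca-6,10-dien-1-yl 4-methylbenzenesulfonate | C/C(=C\CC[C@](C)(O[Si](CC)(CC)CC)[C@H](O)COS(=O)(=O)c1ccc(C)cc1)CCC=C(C)C
F3 | step 6 | (R)-2-[(2S,5E)-6,10-dimethyl-2-(triethylsilyloxy)undeca-5,9-dien-2-yl]oxirane | C/C(=C\CC[C@](C)(O[Si](CC)(CC)CC)[C@H]1CO1)CCC=C(C)C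
F4 | step 7 | (6R)-6-(tert-butyldimethylsilyloxy)-2-[(2S,3S,6E)-2-hydroxy-3,7,11-trimethyl-3-(triethylsilyloxy)dodeca-6,10-dien-1-yl]-3-methoxycyclohex-2-en-1-one | C/C(=C\CC[C@](C)(O[Si](CC)(CC)CC)[C@@H](O)CC1=C(OC)CC[C@@H](O[Si](C)(C)C(C)(C)C)C1=O)CCC=C(C)C
F5 | step 2 | 3-methoxycyclohex-2-en-1-one (commercial) | COC1=CC(=O)CCC1
F6 | step 2 | 2-(trimethylsilyloxy)-4-methoxycyclohexa-1,3-diene | COC1=CC(O[Si](C)(C)C)=CCC1
F7 | step 2 | (R)-6-hydroxy-3-methoxycyclohex-2-en-1-one | COC1=CC(=O)[C@H](O)CC1
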